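**Plan**
- Ring B is numbered C1 (O–ring A), C2 (Me), C3 (OMe), C4 (H), C5 (iPr), C6 (O–ring C). The retrosynthesis first takes the quinone back to a benzyl/methyl-protected hydroquinone, then cuts the ring A–O bond at C1, then cuts ring B at C5–C6 and C1–C2, and last the C6–O-linked malonate back to a ring C phenol.
- Enabling feature: C1–C3 of ring B form a 2-methylresorcinol pattern, which maps onto a 2-methylcyclohexane-1,3-dione. The oxygen at C6 sits beside the isopropyl at C5, so C6 can be a malonate carbon that already carries the ring C oxygen and C5 the β-carbon of an enone.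
- Forward: ring C is made first from thymol, its phenol is alkylated by a chloromalonate, and ring B is grown on that oxygen by Michael–Claisen annulation. Regioselective O-methylation and palladium-catalysed decarboxylation–dehydrogenation of the remaining allyl ester aromatize ring B to a single methoxyphenol.
- Ring A (from carvacrol) is then attached through a symmetric diaryliodonium salt; hydrogenolysis and PhI(OAc)2 oxidation release the quinone of ring C.
- Stereochemistry: the target has none. The sp3 centres of the annulation are formed without control and erased on aromatization.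

Key step: step 9

Remark: the malonate is carried as its diallyl ester so that the ester left after the annulation can be removed under palladium catalysis; thymol, carvacrol, diallyl malonate, isobutyraldehyde and diethyl (2-oxobutyl)phosphonate are taken as commercial.

**Route**

Step 1
Reactants: 1 thymol [5-methyl-2-(propan-2-yl)phenol]
Product: 2 4-bromo-5-methyl-2-(propan-2-yl)phenol
Conditions: NBS, MeCN, 0 °C to rt
Reagents that add atoms: N-bromosuccinimide, O=C1CCC(=O)N1Br
Why: Electrophilic aromatic bromination of a phenol in MeCN should go to the free para position, the standard way to 4-bromothymol.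

Step 2
Reactants: 2 4-bromo-5-methyl-2-(propan-2-yl)phenol
Product: 3 4-methoxy-5-methyl-2-(propan-2-yl)phenol
Conditions: NaOMe (5 equiv), CuBr (10 mol %), MeOH/DMF, 110 °C; then aq. HCl
Reagents that add atoms: sodium methoxide (NaOMe), [Na+].[O-]C
Why: Copper-catalysed Ullmann-type methoxylation of an aryl bromide is known to work on unprotected bromophenols (as in the conversion of bromohydroxybenzaldehydes to their methoxy analogues), so the hydroxyl needs no protection.

Step 3
Reactants: 3 4-methoxy-5-methyl-2-(propan-2-yl)phenol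
Product: 5 2-hydroxy-5-methoxy-6-methyl-3-(propan-2-yl)benzaldehyde, via salicyl alcohol 4 (not isolated)
Conditions: MgCl2, Et3N, (CH2O)n, MeCN, reflux; then aq. HCl
Reagents that add atoms: paraformaldehyde (as formaldehyde), C=O
Why: In the magnesium-mediated ortho-formylation (Casiraghi–Skattebøl reaction) the magnesium phenoxide delivers formaldehyde only to the single free ortho carbon, and the hydroxymethyl phenol 4 is oxidized in the flask by hydride transfer to a second formaldehyde.

Step 4
Reactants: 5 2-hydroxy-5-methoxy-6-methyl-3-(propan-2-yl)benzaldehyde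
Product: 6 2-(benzyloxy)-5-methoxy-6-methyl-3-(propan-2-yl)benzaldehyde
Conditions: BnBr, K2CO3, DMF, 60 °C
Reagents that add atoms: benzyl bromide, BrCc1ccccc1
Why: Williamson etherification of the salicylaldehyde phenoxide; the benzyl group marks the oxygen that will later become a quinone carbonyl and can be removed by hydrogenolysis.

Step 5
Reactants: 6 2-(benzyloxy)-5-methoxy-6-methyl-3-(propan-2-yl)benzaldehyde
Product: 8 2-(benzyloxy)-5-methoxy-6-methyl-3-(propan-2-yl)phenol, via aryl formate 7 (not isolated)
Conditions: mCPBA, CH2Cl2, 0 °C to rt; then K2CO3 (cat.), MeOH, rt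
Reagents that add atoms: 3-chloroperoxybenzoic acid, OOC(=O)c1cccc(Cl)c1
Why: Baeyer–Villiger (Dakin-type) oxidation, in which the electron-rich ortho-alkoxyaryl group migrates in preference to hydrogen, followed by methanolysis of the formate.

Step 6
Reactants: 9 diallyl malonate [bis(prop-2-en-1-yl) propanedioate]
Product: 10 bis(prop-2-en-1-yl) 2-chloropropanedioate
Conditions: SO2Cl2 (1.05 equiv), neat, 40–45 °C, dark
Reagents that add atoms: sulfuryl chloride, O=S(=O)(Cl)Cl
Why: Electrophilic α-chlorination of a malonate through its enol, the usual preparation of chloromalonates, which allyl esters tolerate as in the known chlorination of allyl acetoacetate.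

Step 7
Reactants: 8 2-(benzyloxy)-5-methoxy-6-methyl-3-(propan-2-yl)phenol; 10 bis(prop-2-en-1-yl) 2-chloropropanedioate
Product: 11 bis(prop-2-en-1-yl) 2-[2-(benzyloxy)-5-methoxy-6-methyl-3-(propan-2-yl)phenoxy]propanedioate
Conditions: Cs2CO3, MeCN, 60 °C
Reagents that add atoms: none
Why: SN2 O-alkylation of a phenoxide by the doubly activated chloride is the standard entry to aryloxymalonates, and the caesium phenoxide should cope with the two ortho substituents.

Step 8
Reactants: 12 isobutyraldehyde (2-methylpropanal); 13 diethyl (2-oxobutyl)phosphonate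
Product: 14 (E)-6-methylhept-4-en-3-one
Conditions: NaH, THF, 0 °C to rt
Reagents that add atoms: none
Why: Horner–Wadsworth–Emmons olefination of a β-ketophosphonate gives the E-enone cleanly and avoids the regiochemical ambiguity of an aldol condensation with butanone.

Step 9
Reactants: 11 bis(prop-2-en-1-yl) 2-[2-(benzyloxy)-5-methoxy-6-methyl-3-(propan-2-yl)phenoxy]propanedioate; 14 (E)-6-methylhept-4-en-3-one
Product: 16 prop-2-en-1-yl 1-[2-(benzyloxy)-5-methoxy-6-methyl-3-(propan-2-yl)phenoxy]-3-methyl-2,4-dioxo-6-(propan-2-yl)cyclohexane-1-carboxylate (mixture of diastereomers), via Michael adduct 15 (not isolated)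
Conditions: NaH (1.3 equiv) in CH2=CHCH2OH/THF (gives NaOCH2CH=CH2), 11, then 14 (2 equiv), 0 °C to 75 °C; cold 1 M HCl
Reagents that add atoms: none
Why: NaOCH2CH=CH2 deprotonates 11 and the tertiary aryloxymalonate carbanion adds to the isopropyl-bearing β-carbon of 14 to give 15, whose ethyl ketone then enolizes towards its CH2CH3 side and attacks one ester carbonyl with loss of allyloxide. This is the dimedone-type Michael–Claisen annulation of a 2-substituted malonate with an α,β-unsaturated ketone, here with an aryloxy group as the malonate substituent. Ring B closes in the 6-(enolendo)-exo-trig mode, while closure from the other α-carbon of the ketone would give a four-membered ring and does not compete. The sp3 centres created (C1, C6 and, in the keto form, C3 of the cyclohexane) are under no control and need none, because all are flattened when ring B is aromatized. The step needs regiochemistry and a drive against retro-Michael cleavage: the polarity of the partners fixes which carbons join, and deprotonation of the 2-methyl-1,3-dione product pulls the crowded Michael equilibrium forward. Allyloxide in allyl alcohol matches the ester groups, so transesterification is degenerate and the remaining allyl ester is kept for step 11.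

Step 10
Reactants: 16 prop-2-en-1-yl 1-[2-(benzyloxy)-5-methoxy-6-methyl-3-(propan-2-yl)phenoxy]-3-methyl-2,4-dioxo-6-(propan-2-yl)cyclohexane-1-carboxylate
Product: 17 prop-2-en-1-yl 1-[2-(benzyloxy)-5-methoxy-6-methyl-3-(propan-2-yl)phenoxy]-4-methoxy-3-methyl-2-oxo-6-(propan-2-yl)cyclohex-3-ene-1-carboxylate (mixture of diastereomers)
Conditions: Me2SO4, K2CO3, acetone, reflux
Reagents that add atoms: dimethyl sulfate, COS(=O)(=O)OC
Why: O-alkylation of a cyclic 1,3-dione enolate should take place at the oxygen remote from the quaternary carbon, as in enol ether formation from 4,4-disubstituted cyclohexane-1,3-diones, which places the methoxy group on the carbon that becomes C3 of ring B.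

Step 11
Reactants: 17 prop-2-en-1-yl 1-[2-(benzyloxy)-5-methoxy-6-methyl-3-(propan-2-yl)phenoxy]-4-methoxy-3-methyl-2-oxo-6-(propan-2-yl)cyclohex-3-ene-1-carboxylate
Product: 19 2-[2-(benzyloxy)-5-methoxy-6-methyl-3-(propan-2-yl)phenoxy]-5-methoxy-6-methyl-3-(propan-2-yl)phenol, via cyclohexadienone 18 (not isolated)
Conditions: Pd(OAc)2 (5 mol %), Ph2PCH2CH2PPh2 (5 mol %), MeCN, reflux
Reagents that add atoms: none
Why: Tsuji decarboxylation–dehydrogenation of an α,α-disubstituted allyl β-keto ester: oxidative addition to zerovalent palladium formed in the flask, loss of CO2 to the palladium enolate, β-hydride elimination towards the isopropyl-bearing carbon and release of propene give the cross-conjugated dienone 18, which tautomerizes to the phenol.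

Step 12
Reactants: 20 carvacrol [2-methyl-5-(propan-2-yl)phenol]
Product: 21 2-methoxy-1-methyl-4-(propan-2-yl)benzene
Conditions: MeI, K2CO3, acetone, reflux
Reagents that add atoms: iodomethane, CI
Why: Williamson methylation of a phenol.

Step 13
Reactants: 21 2-methoxy-1-methyl-4-(propan-2-yl)benzene
Product: 24 bis[4-methoxy-5-methyl-2-(propan-2-yl)phenyl]iodonium 4-methylbenzenesulfonate, via aryl iodide 22 (not isolated), via hydroxy(tosyloxy)iodoarene 23 (not isolated)
Conditions: I2 (1 equiv), 21 (4.2 equiv), mCPBA (3 equiv), TsOH·H2O, CH2Cl2, rt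
Reagents that add atoms: iodine, II; 4-methylbenzenesulfonic acid, Cc1ccc(cc1)S(=O)(=O)O
Why: Known one-pot route to symmetric electron-rich diaryliodonium tosylates: oxidative iodination para to the methoxy group, oxidation of 22 to the trivalent iodine species 23, and electrophilic substitution of a second molecule of 21 at the same para position.

Step 14
Reactants: 19 2-[2-(benzyloxy)-5-methoxy-6-methyl-3-(propan-2-yl)phenoxy]-5-methoxy-6-methyl-3-(propan-2-yl)phenol; 24 bis[4-methoxy-5-methyl-2-(propan-2-yl)phenyl]iodonium 4-methylbenzenesulfonate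
Product: 25 1-(benzyloxy)-4-methoxy-2-{4-methoxy-2-[4-methoxy-5-methyl-2-(propan-2-yl)phenoxy]-3-methyl-6-(propan-2-yl)phenoxy}-3-methyl-6-(propan-2-yl)benzene
Conditions: NaH (1.05 equiv), THF, 0 °C; then 24 (1.3 equiv), 50 °C
Reagents that add atoms: none
Why: Metal-free O-arylation of a phenoxide by a diaryliodonium salt (ligand exchange and ligand coupling at trivalent iodine) is known to tolerate ortho substituents on both partners, and the symmetric salt leaves no question of which aryl group is transferred.

Step 15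
Reactants: 25 1-(benzyloxy)-4-methoxy-2-{4-methoxy-2-[4-methoxy-5-methyl-2-(propan-2-yl)phenoxy]-3-methyl-6-(propan-2-yl)phenoxy}-3-methyl-6-(propan-2-yl)benzene
Product: 26 4-methoxy-2-{4-methoxy-2-[4-methoxy-5-methyl-2-(propan-2-yl)phenoxy]-3-methyl-6-(propan-2-yl)phenoxy}-3-methyl-6-(propan-2-yl)phenol
Conditions: H2 (1 atm), 10% Pd/C, EtOAc/EtOH, rt
Reagents that add atoms: none
Why: Hydrogenolysis of the benzyl ether frees the only phenol of the molecule, while methyl and diaryl ethers are inert under these conditions.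

Step 16
Reactants: 26 4-methoxy-2-{4-methoxy-2-[4-methoxy-5-methyl-2-(propan-2-yl)phenoxy]-3-methyl-6-(propan-2-yl)phenoxy}-3-methyl-6-(propan-2-yl)phenol
Product: 28 2-{4-methoxy-2-[4-methoxy-5-methyl-2-(propan-2-yl)phenoxy]-3-methyl-6-(propan-2-yl)phenoxy}-3-methyl-6-(propan-2-yl)cyclohexa-2,5-diene-1,4-dione (target), via quinone hemiketal 27 (not isolated)
Conditions: PhI(OAc)2 (1.2 equiv), MeCN/H2O (2:1), 0 °C
Reagents that add atoms: water, O
Why: Oxidative dearomatization of a para-methoxyphenol by a trivalent iodine reagent: only ring C has a free hydroxyl, water attacks the para carbon bearing OMe to give 27, and loss of methanol should give the para-quinone while the fully etherified rings A and B stay untouched.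

**Compound list**

1 | thymol, 5-methyl-2-(propan-2-yl)phenol | Cc1ccc(C(C)C)c(O)c1 | starting material
2 | 4-bromo-5-methyl-2-(propan-2-yl)phenol | Cc1cc(O)c(C(C)C)cc1Br | intermediate
3 | 4-methoxy-5-methyl-2-(propan-2-yl)phenol | COc1cc(C(C)C)c(O)cc1C | intermediate
4 | 2-(hydroxymethyl)-4-methoxy-3-methyl-6-(propan-2-yl)phenol | COc1cc(C(C)C)c(O)c(CO)c1C | intermediate (not isolated)
5 | 2-hydroxy-5-methoxy-6-methyl-3-(propan-2-yl)benzaldehyde | COc1cc(C(C)C)c(O)c(C=O)c1C | intermediate
6 | 2-(benzyloxy)-5-methoxy-6-methyl-3-(propan-2-yl)benzaldehyde | COc1cc(C(C)C)c(OCc2ccccc2)c(C=O)c1C | intermediate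
7 | 2-(benzyloxy)-5-methoxy-6-methyl-3-(propan-2-yl)phenyl formate | COc1cc(C(C)C)c(OCc2ccccc2)c(OC=O)c1C | intermediate (not isolated)
8 | 2-(benzyloxy)-5-methoxy-6-methyl-3-(propan-2-yl)phenol | COc1cc(C(C)C)c(OCc2ccccc2)c(O)c1C | intermediate
9 | diallyl malonate, bis(prop-2-en-1-yl) propanedioate | C=CCOC(=O)CC(=O)OCC=C | starting material
10 | bis(prop-2-en-1-yl) 2-chloropropanedioate | C=CCOC(=O)C(Cl)C(=O)OCC=C | intermediate
11 | bis(prop-2-en-1-yl) 2-[2-(benzyloxy)-5-methoxy-6-methyl-3-(propan-2-yl)phenoxy]propanedioate | C=CCOC(=O)C(Oc1c(C)c(OC)cc(C(C)C)c1OCc1ccccc1)C(=O)OCC=C | intermediate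
12 | isobutyraldehyde, 2-methylpropanal | CC(C)C=O | starting material
13 | diethyl (2-oxobutyl)phosphonate | CCC(=O)CP(=O)(OCC)OCC | starting material
14 | (E)-6-methylhept-4-en-3-one | CCC(=O)/C=C/C(C)C | intermediate
15 | bis(prop-2-en-1-yl) 2-[2-(benzyloxy)-5-methoxy-6-methyl-3-(propan-2-yl)phenoxy]-2-(2-methyl-5-oxoheptan-3-yl)propanedioate (racemic) | C=CCOC(=O)C(Oc1c(C)c(OC)cc(C(C)C)c1OCc1ccccc1)(C(=O)OCC=C)C(CC(=O)CC)C(C)C | intermediate (not isolated)
16 | prop-2-en-1-yl 1-[2-(benzyloxy)-5-methoxy-6-methyl-3-(propan-2-yl)phenoxy]-3-methyl-2,4-dioxo-6-(propan-2-yl)cyclohexane-1-carboxylate (mixture of diastereomers) | C=CCOC(=O)C1(Oc2c(C)c(OC)cc(C(C)C)c2OCc2ccccc2)C(=O)C(C)C(=O)CC1C(C)C | intermediate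
17 | prop-2-en-1-yl 1-[2-(benzyloxy)-5-methoxy-6-methyl-3-(propan-2-yl)phenoxy]-4-methoxy-3-methyl-2-oxo-6-(propan-2-yl)cyclohex-3-ene-1-carboxylate (mixture of diastereomers) | C=CCOC(=O)C1(Oc2c(C)c(OC)cc(C(C)C)c2OCc2ccccc2)C(=O)C(C)=C(OC)CC1C(C)C | intermediate
18 | 2-[2-(benzyloxy)-5-methoxy-6-methyl-3-(propan-2-yl)phenoxy]-5-methoxy-6-methyl-3-(propan-2-yl)cyclohexa-2,5-dien-1-one | CC1=C(OC)CC(C(C)C)=C(Oc2c(C)c(OC)cc(C(C)C)c2OCc2ccccc2)C1=O | intermediate (not isolated)
19 | 2-[2-(benzyloxy)-5-methoxy-6-methyl-3-(propan-2-yl)phenoxy]-5-methoxy-6-methyl-3-(propan-2-yl)phenol | Cc1c(O)c(Oc2c(C)c(OC)cc(C(C)C)c2OCc2ccccc2)c(C(C)C)cc1OC | intermediate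
20 | carvacrol, 2-methyl-5-(propan-2-yl)phenol | Cc1ccc(C(C)C)cc1O | starting material
21 | 2-methoxy-1-methyl-4-(propan-2-yl)benzene | COc1cc(C(C)C)ccc1C | intermediate
22 | 1-iodo-4-methoxy-5-methyl-2-(propan-2-yl)benzene | COc1cc(C(C)C)c(I)cc1C | intermediate (not isolated)
23 | 1-[hydroxy(tosyloxy)-λ3-iodanyl]-4-methoxy-5-methyl-2-(propan-2-yl)benzene | COc1cc(C(C)C)c(I(O)OS(=O)(=O)c2ccc(C)cc2)cc1C | intermediate (not isolated)
24 | bis[4-methoxy-5-methyl-2-(propan-2-yl)phenyl]iodonium 4-methylbenzenesulfonate | COc1cc(C(C)C)c([I+]c2cc(C)c(OC)cc2C(C)C)cc1C.Cc1ccc(cc1)S(=O)(=O)[O-] | intermediate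
25 | 1-(benzyloxy)-4-methoxy-2-{4-methoxy-2-[4-methoxy-5-methyl-2-(propan-2-yl)phenoxy]-3-methyl-6-(propan-2-yl)phenoxy}-3-methyl-6-(propan-2-yl)benzene | COc1cc(C(C)C)c(Oc2c(C)c(OC)cc(C(C)C)c2Oc2c(C)c(OC)cc(C(C)C)c2OCc2ccccc2)cc1C | intermediate
26 | 4-methoxy-2-{4-methoxy-2-[4-methoxy-5-methyl-2-(propan-2-yl)phenoxy]-3-methyl-6-(propan-2-yl)phenoxy}-3-methyl-6-(propan-2-yl)phenol | COc1cc(C(C)C)c(Oc2c(C)c(OC)cc(C(C)C)c2Oc2c(C)c(OC)cc(C(C)C)c2O)cc1C | intermediate
27 | 4-hydroxy-4-methoxy-2-{4-methoxy-2-[4-methoxy-5-methyl-2-(propan-2-yl)phenoxy]-3-methyl-6-(propan-2-yl)phenoxy}-3-methyl-6-(propan-2-yl)cyclohexa-2,5-dien-1-one | COc1cc(C(C)C)c(Oc2c(C)c(OC)cc(C(C)C)c2OC2=C(C)C(O)(OC)C=C(C(C)C)C2=O)cc1C | intermediate (not isolated)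
28 | 2-{4-methoxy-2-[4-methoxy-5-methyl-2-(propan-2-yl)phenoxy]-3-methyl-6-(propan-2-yl)phenoxy}-3-methyl-6-(propan-2-yl)cyclohexa-2,5-diene-1,4-dione | COc1cc(C(C)C)c(Oc2c(C)c(OC)cc(C(C)C)c2OC2=C(C)C(=O)C=C(C(C)C)C2=O)cc1C | target

**Count and risks**

Total step count: 16. Longest linear sequence: 12 steps (steps 1–5, 7, 9–11 and 14–16, from thymol).

Steps most likely to fail:

1. Step 9. A tertiary carbanion has to attack a β-carbon that carries an isopropyl group; slow addition, reversal of the Michael step before ring closure, and base-induced deconjugation or self-condensation of the enone could all erode conversion. The fallback makes the two bonds in separate, kinetically controlled operations. It sets out from 11, which is silylated (Me3SiOTf, Et3N, CH2Cl2, 0 °C) to the ketene silyl acetal prop-2-en-1-yl 2-[2-(benzyloxy)-5-methoxy-6-methyl-3-(propan-2-yl)phenoxy]-3-(prop-2-en-1-yloxy)-3-[(trimethylsilyl)oxy]prop-2-enoate F1. A TiCl4-promoted Mukaiyama–Michael addition of F1 to 14 (CH2Cl2, −78 °C) should give, after aqueous work-up, the adduct 15, now isolated. Kinetic deprotonation of its ethyl ketone on the less hindered side with LiN(SiMe3)2 (2.2 equiv, THF, −78 to 0 °C) and Claisen closure bring the route back at 16.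

2. Step 11. Reductive elimination to the α-allyl ketone, or simple protonation of the palladium enolate, may outrun β-hydride elimination towards the crowded isopropyl-bearing carbon. The fallback separates decarboxylation from dehydrogenation and sets out from 17. Pd(OAc)2/PPh3 with HCO2H/Et3N in THF (decarboxylation–hydrogenolysis of the allyl ester) should give 6-[2-(benzyloxy)-5-methoxy-6-methyl-3-(propan-2-yl)phenoxy]-3-methoxy-2-methyl-5-(propan-2-yl)cyclohex-2-en-1-one F2. Its kinetic α'-enolate (LiN(iPr)2, THF, −78 °C) is trapped with PhSeCl to give 6-[2-(benzyloxy)-5-methoxy-6-methyl-3-(propan-2-yl)phenoxy]-3-methoxy-2-methyl-6-(phenylselanyl)-5-(propan-2-yl)cyclohex-2-en-1-one F3. Oxidation with H2O2/pyridine at 0 °C and syn-elimination of the selenoxide lead through 18 back to the route at 19.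

3. Step 14. Ligand coupling of an electron-rich, ortho-isopropyl aryl group onto a phenoxide with two ortho substituents may be slow, and base-induced decomposition of the salt (aryne formation) could then compete. The fallback forms the same C–O bond by copper catalysis and sets out from 19. The aryl iodide 22 is prepared in isolable form from 21 (N-iodosuccinimide, cat. CF3CO2H, MeCN) and coupled with 19 in an Ullmann diaryl ether synthesis (CuI, picolinic acid, K3PO4, DMSO, 100 °C), returning to the route at 25. No compound outside the list arises (F0).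

**Further compounds**

F1 | step 9 | prop-2-en-1-yl 2-[2-(benzyloxy)-5-methoxy-6-methyl-3-(propan-2-yl)phenoxy]-3-(prop-2-en-1-yloxy)-3-[(trimethylsilyl)oxy]prop-2-enoate | C=CCOC(=O)C(Oc1c(C)c(OC)cc(C(C)C)c1OCc1ccccc1)=C(OCC=C)O[Si](C)(C)C
F2 | step 11 | 6-[2-(benzyloxy)-5-methoxy-6-methyl-3-(propan-2-yl)phenoxy]-3-methoxy-2-methyl-5-(propan-2-yl)cyclohex-2-en-1-one | CC1=C(OC)CC(C(C)C)C(Oc2c(C)c(OC)cc(C(C)C)c2OCc2ccccc2)C1=O
F3 | step 11 | 6-[2-(benzyloxy)-5-methoxy-6-methyl-3-(propan-2-yl)phenoxy]-3-methoxy-2-methyl-6-(phenylselanyl)-5-(propan-2-yl)cyclohex-2-en-1-one | CC1=C(OC)CC(C(C)C)C(Oc2c(C)c(OC)cc(C(C)C)c2OCc2ccccc2)([Se]c2ccccc2)C1=O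
F0 | step 14 | none | none
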